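Early on, the alder and larch runs look alike once the J made is set against the X charged. X is the limiting reagent, the one charged in the smaller amount in both runs (150 mM in alder against 225 mM of Z), so we write its balance, and as a first guess we take it that each minute X loses a fixed share of what is present. Taking the first reading of each run as X lost, the making constant is 0.0167 min⁻¹ in alder and 0.0171 min⁻¹ in larch. The order in X therefore reads about one; the first readings give 1.05.

the same everywhere: Z 225 mM

| flask | X | L | time |
|---|---|---|---|
| alder | 150 mM | 4.50 mM |  |
| larch | 220 mM | 4.50 mM |  |
| ash | 150 mM | 22.0 mM | 60 min |

| alder run: time / min | alder run: [J] / mM | larch run: time / min | larch run: [J] / mM |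
|---|---|---|---|
| 10 | 23.1 | 10 | 34.6 |
| 20 | 43.1 | 20 | 61.3 |
| 30 | 58.0 | 30 | 81.6 |
| 40 | 66.5 | 40 | 97.2 |
| 50 | 72.1 | 50 | 107.4 |
| 60 | 77.7 | 60 | 112.4 |

(each reading ± 0.8 mM)

* the exponent of [X] in the starting rate at the charge of the alder run (at the point where two percent of the X have become J) (one fixed amount of J, the same in the runs compared)
* J in the ash run at 60 min, as a share of the X charged

Now the balance of J. Around 50 min in the alder run, the X left by that constant should feed J at 1.09 mM min⁻¹, but the readings from 40 min to 60 min climb at 0.560 mM min⁻¹. If the gap is J being lost, dividing it by the 72.1 mM of J present gives 0.00731 min⁻¹. The larch run, treated the same way, gives 0.00782 min⁻¹. Their mean, 0.00757 min⁻¹, is what we carry: the leak constant, the share of the J present that is lost each minute.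

The ash run has 4.89 times the catalyst of alder. Assuming the making constant follows the catalyst, it becomes 0.0818 min⁻¹, which by this estimate leaves 0.739% of the X at 60 min. For two first-order steps in a row, J as a share of the X charged is the making constant over its excess above the leak, times the difference of the two exponentials. Our reckoning gives 69.2%. The forecast stands higher, at 78%, with an order of 1.05, and reads the sag differently: “This suggests reversibility, or product competing for the catalyst, rather than simple timed catalyst death.”

The order in X at the alder charge comes out at 1.0 and the ash run gives 64.8%, so the forecast's order holds and its yield is 13 percentage points too high.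

    L + X → Vy + E (5.850 L mol⁻¹ min⁻¹)
    Vy + Z → J + L (50.22 L mol⁻¹ min⁻¹)
    J → Jy (0.008760 min⁻¹)
    X + Z ⇌ XZ, settled at all times (1.910 L mol⁻¹)

The shortfall in the ash run comes from the loss of J to Jy: with that step taken away, the same run ends at 99.8%. By our estimated making constant, J in the ash run is formed on average about 12.2 min after the start, which leaves it roughly 47.8 min exposed to the leak. Our leak constant keeps 69.7% of J over that wait, while the 64.8% of the ash run, read the same way, asks for a leak constant of 0.00903 min⁻¹.

(The data come from a simulation from invented constants; noise was put on by code.)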